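**Retrosynthetic overview**
- Last step: one-pot BCl3 unmasking (two benzyl ethers on the 5,7-dihydroxy half, the peri 5-OMe on the dimethoxy half).
- C2–C1′ bond of the 5,7-dihydroxyflavone half: Negishi coupling of a C2-zincated 5,7-bis(benzyloxy)chromone (reversed-polarity chromone C2) with a ring B aryl triflate.
- Key biaryl bond C8–C2′: metal-free arylation of intact 4′,5,7-trimethoxyflavone at C8 by a quinone monoacetal acting as an enolonium equivalent; the phenol OH it leaves marks C1′ and becomes the triflate.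
- Ring order: the three rings of the dimethoxy half come intact from apigenin; ring B of the second half is aromatised from the dienone in the key step; its pyranone ring C is closed separately on phloroacetophenone (ring A); no ring is formed after the union.

Assumption: the SMILES has no stereodescriptor and the molecule has no stereocentre; the C8–C2′ axis is treated as configurationally undefined, so the compound is made as drawn.

**Step 1**
Reactants: 1 apigenin (5,7-dihydroxy-2-(4-hydroxyphenyl)-4H-chromen-4-one)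
Product: 2 4′,5,7-trimethoxyflavone (5,7-dimethoxy-2-(4-methoxyphenyl)-4H-chromen-4-one)
Conditions: Me2SO4 (6 equiv), K2CO3, acetone, reflux, 36 h
Reagents that add atoms: dimethyl sulfate, COS(=O)(=O)OC
Why: Williamson-type permethylation of the three phenols, the hydrogen-bonded 5-OH reacting last under prolonged reflux; no stereocentre.

**Step 2**
Reactants: 2 4′,5,7-trimethoxyflavone; 3 4,4-dimethoxycyclohexa-2,5-dien-1-one (quinone monoacetal)
Product: 4 8-(2-hydroxy-5-methoxyphenyl)-5,7-dimethoxy-2-(4-methoxyphenyl)-4H-chromen-4-one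
Conditions: 3 (1.5 equiv, slow addition), C6F5CO2H (1 equiv), (CF3)2CHOH/CH2Cl2, 0 °C to rt
Reagents that add atoms: none
Why: Proposed new method: the acid/hexafluoroisopropanol-activated monoacetal 3 acts as an enolonium (alpha-carbonyl cation) equivalent, so C8 of 2 (activated by O1, 7-OMe and the para 5-OMe; the site where 5,7-dimethoxyflavones are iodinated) attacks the carbon alpha to the dienone carbonyl in an SN2′ displacement of one acetal methoxy group, and the dienone then tautomerises to the 2-aryl-4-methoxyphenol, joining two carbons that are both normally nucleophilic; the closest known reaction type is the acid-promoted quinone monoacetal–alkoxyarene biaryl coupling, not yet shown for a flavone nucleophile; no stereocentre is formed.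

**Step 3**
Reactants: 4 8-(2-hydroxy-5-methoxyphenyl)-5,7-dimethoxy-2-(4-methoxyphenyl)-4H-chromen-4-one
Product: 5 2-[5,7-dimethoxy-2-(4-methoxyphenyl)-4-oxo-4H-chromen-8-yl]-4-methoxyphenyl trifluoromethanesulfonate
Conditions: Tf2O (1.3 equiv), pyridine, CH2Cl2, 0 °C
Reagents that add atoms: trifluoromethanesulfonic anhydride, O=S(=O)(OS(=O)(=O)C(F)(F)F)C(F)(F)F
Why: O-sulfonylation of the only free phenol turns the oxygen left by the key step into a cross-coupling leaving group at C1′; no stereocentre.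

**Step 4**
Reactants: 6 2′,4′,6′-trihydroxyacetophenone
Product: 7 1-[2,4-bis(benzyloxy)-6-hydroxyphenyl]ethan-1-one
Conditions: BnBr (2.1 equiv), K2CO3, DMF, rt
Reagents that add atoms: benzyl bromide, BrCc1ccccc1
Why: Williamson etherification stops at the dibenzyl ether because the last ortho OH is hydrogen-bonded to the ketone and much less nucleophilic.

**Step 5**
Reactants: 7 1-[2,4-bis(benzyloxy)-6-hydroxyphenyl]ethan-1-one
Product: 9 5,7-bis(benzyloxy)-4H-chromen-4-one, via enaminone 8 (not isolated)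
Conditions: Me2NCH(OMe)2, toluene, 95 °C; then 2 M HCl, CH2Cl2, 40 °C
Reagents that add atoms: N,N-dimethylformamide dimethyl acetal, COC(OC)N(C)C
Why: Enaminone condensation at the acetyl methyl followed by acid-promoted intramolecular oxa-Michael addition and loss of dimethylamine closes the pyranone ring (enaminone chromone synthesis).

**Step 6**
Reactants: 9 5,7-bis(benzyloxy)-4H-chromen-4-one; 5 2-[5,7-dimethoxy-2-(4-methoxyphenyl)-4-oxo-4H-chromen-8-yl]-4-methoxyphenyl trifluoromethanesulfonate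
Product: 11 5,7-bis(benzyloxy)-2-{2-[5,7-dimethoxy-2-(4-methoxyphenyl)-4-oxo-4H-chromen-8-yl]-4-methoxyphenyl}-4H-chromen-4-one, via chromon-2-ylzinc chloride 10 (not isolated)
Conditions: 9, TMPZnCl·LiCl (1.2 equiv), THF, 25 °C; then 5, Pd(OAc)2 (5 mol %), SPhos (10 mol %), THF, 60 °C
Reagents that add atoms: none
Why: The magnesium-free TMP zinc base metalates the most acidic C2–H next to the ring oxygen, turning the normally electrophilic beta carbon of the pyranone into a nucleophile that undergoes Negishi coupling with the hindered aryl triflate under SPhos ligation.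

**Step 7**
Reactants: 11 5,7-bis(benzyloxy)-2-{2-[5,7-dimethoxy-2-(4-methoxyphenyl)-4-oxo-4H-chromen-8-yl]-4-methoxyphenyl}-4H-chromen-4-one
Product: 12 5,7-dihydroxy-2-{2-[5-hydroxy-7-methoxy-2-(4-methoxyphenyl)-4-oxo-4H-chromen-8-yl]-4-methoxyphenyl}-4H-chromen-4-one (target)
Conditions: BCl3 (8 equiv), C6HMe5 (6 equiv), CH2Cl2, −78 to 0 °C; then MeOH/H2O
Reagents that add atoms: none
Why: BCl3 cleaves both benzyl aryl ethers (benzyl cation trapped by pentamethylbenzene) and, through chelation to the C4 carbonyl, only the peri 5-OMe, while the 7-OMe and both anisole-type methyl ethers survive (Lewis-acid ether cleavage).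

**Compound list**
1 | apigenin, 5,7-dihydroxy-2-(4-hydroxyphenyl)-4H-chromen-4-one | O=c1cc(-c2ccc(O)cc2)oc2cc(O)cc(O)c12 | starting material
2 | 5,7-dimethoxy-2-(4-methoxyphenyl)-4H-chromen-4-one | COc1ccc(-c2cc(=O)c3c(OC)cc(OC)cc3o2)cc1 | intermediate
3 | 4,4-dimethoxycyclohexa-2,5-dien-1-one | COC1(OC)C=CC(=O)C=C1 | starting material
4 | 8-(2-hydroxy-5-methoxyphenyl)-5,7-dimethoxy-2-(4-methoxyphenyl)-4H-chromen-4-one | COc1ccc(-c2cc(=O)c3c(OC)cc(OC)c(-c4cc(OC)ccc4O)c3o2)cc1 | intermediate
5 | 2-[5,7-dimethoxy-2-(4-methoxyphenyl)-4-oxo-4H-chromen-8-yl]-4-methoxyphenyl trifluoromethanesulfonate | COc1ccc(-c2cc(=O)c3c(OC)cc(OC)c(-c4cc(OC)ccc4OS(=O)(=O)C(F)(F)F)c3o2)cc1 | intermediate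
6 | 2′,4′,6′-trihydroxyacetophenone | CC(=O)c1c(O)cc(O)cc1O | starting material
7 | 1-[2,4-bis(benzyloxy)-6-hydroxyphenyl]ethan-1-one | CC(=O)c1c(O)cc(OCc2ccccc2)cc1OCc1ccccc1 | intermediate
8 | (E)-1-[2,4-bis(benzyloxy)-6-hydroxyphenyl]-3-(dimethylamino)prop-2-en-1-one | CN(C)/C=C/C(=O)c1c(O)cc(OCc2ccccc2)cc1OCc1ccccc1 | intermediate
9 | 5,7-bis(benzyloxy)-4H-chromen-4-one | O=c1ccoc2cc(OCc3ccccc3)cc(OCc3ccccc3)c12 | intermediate
10 | [5,7-bis(benzyloxy)-4-oxo-4H-chromen-2-yl]zinc chloride | O=c1cc([Zn]Cl)oc2cc(OCc3ccccc3)cc(OCc3ccccc3)c12 | intermediate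
11 | 5,7-bis(benzyloxy)-2-{2-[5,7-dimethoxy-2-(4-methoxyphenyl)-4-oxo-4H-chromen-8-yl]-4-methoxyphenyl}-4H-chromen-4-one | COc1ccc(-c2cc(=O)c3c(OC)cc(OC)c(-c4cc(OC)ccc4-c4cc(=O)c5c(OCc6ccccc6)cc(OCc6ccccc6)cc5o4)c3o2)cc1 | intermediate
12 | 5,7-dihydroxy-2-{2-[5-hydroxy-7-methoxy-2-(4-methoxyphenyl)-4-oxo-4H-chromen-8-yl]-4-methoxyphenyl}-4H-chromen-4-one | COc1ccc(-c2cc(=O)c3c(O)cc(OC)c(-c4cc(OC)ccc4-c4cc(=O)c5c(O)cc(O)cc5o4)c3o2)cc1 | target

**Totals**
Total step count: 7. Longest linear sequence: 5 (steps 1, 2, 3, 6, 7).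

**Three steps most likely to fail**

Step 2 (quinone monoacetal arylation of the flavone). The flavone ring A may be too weakly nucleophilic, or the product phenol may react again with 3. Fallback, setting out from 2: iodinate at C8 with N-iodosuccinimide in CF3CO2H/CH2Cl2 to give 8-iodo-5,7-dimethoxy-2-(4-methoxyphenyl)-4H-chromen-4-one F1. Then run a Suzuki–Miyaura coupling of F1 with commercial (2-hydroxy-5-methoxyphenyl)boronic acid (Pd(PPh3)4, K2CO3, dioxane/H2O, 90 °C). This returns to the route at 4 and replaces the enolonium arylation with a conventional halide/boronic acid cross-coupling.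

Step 6 (C2 zincation and Negishi coupling). Zincation could be diverted to C3 by the 5-alkoxy/carbonyl chelate, or the hindered triflate could couple poorly. Fallback, setting out from 5: reductive carbonylation (CO/H2, Pd(OAc)2, dppp, pyridine, DMF, 100 °C) gives 2-[5,7-dimethoxy-2-(4-methoxyphenyl)-4-oxo-4H-chromen-8-yl]-4-methoxybenzaldehyde F2. Claisen–Schmidt condensation of F2 with 7 (KOH, EtOH/THF, rt) gives (E)-1-[2,4-bis(benzyloxy)-6-hydroxyphenyl]-3-{2-[5,7-dimethoxy-2-(4-methoxyphenyl)-4-oxo-4H-chromen-8-yl]-4-methoxyphenyl}prop-2-en-1-one F3. Oxidative cyclisation of F3 (catalytic I2, DMSO, 120 °C) returns to the route at 11. Here the second pyranone ring is built on the biaryl instead of being coupled on as a preformed chromone.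

Step 7 (one-pot BCl3 deprotection). Debenzylation and 5-O-demethylation may not go to completion together, or ring benzylation may compete. Fallback, setting out from 11: hydrogenolysis (H2, Pd/C, THF/MeOH, rt) gives 5,7-dihydroxy-2-{2-[5,7-dimethoxy-2-(4-methoxyphenyl)-4-oxo-4H-chromen-8-yl]-4-methoxyphenyl}-4H-chromen-4-one F4. Chelation-controlled demethylation of the single peri 5-OMe of F4 (AlCl3, MeCN, 50 °C) then returns to the route at 12. This separates the two deprotections into orthogonal reductive and Lewis-acid stages.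

**Further compounds**
F1 | step 2 | 8-iodo-5,7-dimethoxy-2-(4-methoxyphenyl)-4H-chromen-4-one | COc1ccc(-c2cc(=O)c3c(OC)cc(OC)c(I)c3o2)cc1
F2 | step 6 | 2-[5,7-dimethoxy-2-(4-methoxyphenyl)-4-oxo-4H-chromen-8-yl]-4-methoxybenzaldehyde | COc1ccc(-c2cc(=O)c3c(OC)cc(OC)c(-c4cc(OC)ccc4C=O)c3o2)cc1
F3 | step 6 | (E)-1-[2,4-bis(benzyloxy)-6-hydroxyphenyl]-3-{2-[5,7-dimethoxy-2-(4-methoxyphenyl)-4-oxo-4H-chromen-8-yl]-4-methoxyphenyl}prop-2-en-1-one | COc1ccc(-c2cc(=O)c3c(OC)cc(OC)c(-c4cc(OC)ccc4/C=C/C(=O)c4c(O)cc(OCc5ccccc5)cc4OCc4ccccc4)c3o2)cc1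
F4 | step 7 | 5,7-dihydroxy-2-{2-[5,7-dimethoxy-2-(4-methoxyphenyl)-4-oxo-4H-chromen-8-yl]-4-methoxyphenyl}-4H-chromen-4-one | COc1ccc(-c2cc(=O)c3c(OC)cc(OC)c(-c4cc(OC)ccc4-c4cc(=O)c5c(O)cc(O)cc5o4)c3o2)cc1
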